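**Remark on the chemistry.** The sense of induction of the chiral acid in step 6 cannot be derived from first principles; it is assumed that one of its two accessible enantiomers gives (6S,7S)-9, and that enantiomer is used.

**Locants used throughout.** Ring A is the trimethoxybenzene ring; its carbon Ca carries C6 and its carbon Cf carries the spiro carbon Cs. Ring B is Cs–C9H2–C8–C7–C6–Ca–Cf. Ring C is the dienone. Stereodescriptors refer to these locants.

## Analysis of the target

The target contains three rings: benzene ring A with three adjacent methoxy groups, the seven-membered carbocycle B (Cs–C9H2–C8H(CH3)–C7H(CH3)–C6H(OBz)–Ca–Cf) fused to A, and a 2,6-dimethoxycyclohexa-2,5-dienone ring C joined to B at the spiro carbon Cs. Ring B carries three contiguous stereocentres, C6 (R, benzoate), C7 (S, methyl) and C8 (R, methyl). The C6 oxygen is trans to the C7 methyl and the C7 methyl is trans to the C8 methyl, so the benzoate and the C8 methyl are cis. Cs is quaternary but not stereogenic, because its two ring-C arms are identical. The sensitive groups are the cross-conjugated dienone (acid-induced rearrangement, hydride, soft nucleophiles), the benzoate (hydride, alkoxide) and the benzylic C6–O bond on an electron-rich ring (ionisation). The difficulty lies in closing a medium ring, setting three adjacent stereocentres with no nearby controlling group, and building a quaternary carbon wedged between a methoxy-flanked arene position and ring C. The strategy rests on the C6–C7 bond: C6 bears oxygen and C8 bears a methyl, so O–C6–C7–C8(=CH2) is the retron of a carbonyl-ene reaction between an aldehyde on Ca and a 2-methylbut-2-enyl group on the symmetric, non-stereogenic Cs.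

## Retrosynthetic reasoning

Ring C is removed first, because the dienone is the most fragile part and should be made last. Both C=C bonds of ring C are cut, each between a CH attached to Cs and its methoxy-bearing neighbour. This leads to dialdehyde 15 and 1,3-dimethoxyacetone 16, which supplies the C(OMe)–C(=O)–C(OMe) unit. The two formyl carbons are identical one-carbon arms on Cs, so Cs stays non-stereogenic all the way back. The forward reaction must form two C–C bonds and two C=C bonds without touching the benzoate.

Dialdehyde 15 comes from diol 14 by oxidation, and 14 from acetonide 13 by acetal hydrolysis. The benzoate of 13 is disconnected at the C6–O bond with inversion, giving the C6-epimeric alcohol 12. The ester is placed before ring C exists so that the substitution is run on a robust ether-only substrate, and the cis-alcohol stays available until then as a directing group.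

The C8 stereocentre of 12 is traced back to the exocyclic methylene of 11. In 11 the C6 hydroxyl is cis to the C7 methyl and therefore on the face from which hydrogen must reach C8, so a hydroxyl-directed hydrogenation relays the C6 configuration to C8 before C6 is inverted.

Acetonide 11 comes from triol 10, and 10 from diester 9 by ester reduction. These steps turn the two ester arms into the one-carbon arms needed for ring C and leave the C6 hydroxyl as the only free hydroxyl.

The key disconnection cuts C6–C7 of 9 and returns the hydrogen from the C6 oxygen to the exocyclic carbon on C8. This opens ring B and removes both stereocentres in one move, leading to the achiral aldehyde 8 with an (E)-2-methylbut-2-enyl group on Cs. The forward reaction must close a seven-membered ring, set C6 and C7 relative to each other through the alkene geometry, and set their absolute configuration through a chiral acid.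

Aldehyde 8 is the unmasked form of acetal 7. The Cs–C9 bond of 7 is cut by malonate alkylation to aryl malonate 4 and allylic bromide 6, which comes from alcohol 5. The Cs–Cf bond of 4 is cut by malonate arylation to bromide 2 and dimethyl malonate 3, and 2 is the acetal of aldehyde 1. These are standard bond formations, so the risk is concentrated in the ene step.

## Alternatives that were turned down

Alternative 1: Ring C is disconnected as a Robinson-type annulation. The α-aryl aldehyde A1, which already carries C7 and C8 in its side chain and the future C6 as a silyl-protected primary alcohol, would add through its α-carbon to the enone A2. Aldol condensation of the methoxymethyl carbon with the aldehyde would then close ring C and give the 2-methoxycyclohexenone A3.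
- For it: the annulation of α-aryl aldehydes to 4,4-disubstituted cyclohexenones is textbook chemistry. On ring C its precedent is stronger than that of the dialdehyde annulation chosen here.
- Against it: A3 lacks one methoxy group and one double bond of ring C, so α'-oxygenation, methylation and dehydrogenation must follow.
- Against it: the quaternary carbon of A3 is stereogenic until ring C becomes symmetric, so diastereomer mixtures are carried.
- Against it: C7 and C8 need their own asymmetric synthesis, and ring B must still be closed between C6 and Ca under acid in the presence of an acid-labile enone or dienone, with C6 set separately.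
- Comparison: the chosen route gives up the better ring-C precedent. In return it closes ring B and sets two stereocentres in one catalytic step from an achiral precursor made in five steps.

Alternative 2: Both C–CH3 bonds are cut, leading to the achiral benzocycloheptenone A4 (C6 ketone, C7=C8 alkene, geminal diester at Cs). A copper-catalysed enantioselective conjugate addition of a methylzinc reagent with a chiral phosphoramidite would place the C8 methyl. Trapping the enolate with a methyl electrophile would place the C7 methyl trans to it and give A5.
- For it: asymmetric conjugate methylation of cyclic enones, seven-membered ones included, is among the best-developed asymmetric C–C bond formations. On C7 and C8 this alternative has the stronger precedent.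
- For it: C6 arrives as a ketone, so the trans alcohol could come from a reduction without inversion.
- Against it: A4 is an aryl-conjugated, electron-rich enone and is less electrophilic than simple cycloheptenones.
- Against it: ring B must first be built by a separate ring closure that sets no stereocentre.
- Against it: zinc enolates methylate sluggishly and the α-position of the resulting aryl ketone is prone to proton transfer and over-alkylation.
- Against it: the facial selectivity of the C6 reduction is not secured.
- Comparison: three separate stereo-defining operations on a ring made beforehand are replaced in the chosen route by one ring-forming ene step plus a directed hydrogenation.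

Alternative 3: C6–C7 and C8–C9 are cut at once. The alkyne A7 would be inserted into the C6–C9 bond of the spiro-indanone A6 by a monovalent rhodium carbene catalyst with an aminopyridine co-catalyst. The five-membered ring would expand to ring B and give the benzocycloheptenone A8 with a tetrasubstituted C7=C8 bond.
- For it: two skeletal bonds and both methyl-bearing carbons arrive in one step, and the ring-C carbons are already in place. On convergence it is stronger than the chosen route.
- Against it: A8 has no stereocentre. The tetrasubstituted enone must be reduced enantioselectively, and syn hydrogenation gives the cis-dimethyl isomer, so C7 would have to be epimerised.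
- Against it: the C6 ketone must be reduced selectively.
- Against it: the protected cyclohexanone must be converted into the 2,6-dimethoxydienone by a multi-step double α-oxygenation and dehydrogenation.
- Against it: the bond to be cleaved lies next to a CH2 that is attached to a quaternary carbon, and the reaction needs high temperature.
- Comparison: the chosen route forms only one skeletal bond in its key step, but that step delivers two of the three stereocentres directly and the third follows by relay.

Key step: step 6

## Route

Step 1
Reactants: 1 2-bromo-3,4,5-trimethoxybenzaldehyde
Product: 2 2-bromo-1-(dimethoxymethyl)-3,4,5-trimethoxybenzene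
Conditions: HC(OMe)3, TsOH·H2O (cat.), MeOH, 50 °C
Reagents that add atoms: trimethyl orthoformate, COC(OC)OC; methanol, CO
Why: Acid-catalysed acetalisation driven by the orthoformate as water scavenger. The aldehyde is masked because the basic conditions of steps 2 and 4 would otherwise cause Knoevenagel condensation with the malonate.

Step 2
Reactants: 2 2-bromo-1-(dimethoxymethyl)-3,4,5-trimethoxybenzene; 3 dimethyl malonate
Product: 4 dimethyl 2-[6-(dimethoxymethyl)-2,3,4-trimethoxyphenyl]malonate
Conditions: Pd(OAc)2 (cat.), P(t-Bu)3·HBF4 (cat.), K3PO4, toluene, 100 °C
Reagents that add atoms: none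
Why: Palladium-catalysed α-arylation of a malonate with an aryl bromide; the bulky electron-rich trialkylphosphine is needed for oxidative addition into the electron-rich, doubly ortho-substituted C–Br bond and for reductive elimination of the hindered aryl–malonate bond. The product stays monoarylated because its enolate is too hindered to react again.

Step 3
Reactants: 5 (E)-2-methylbut-2-en-1-ol
Product: 6 (E)-1-bromo-2-methylbut-2-ene
Conditions: PBr3 (0.4 equiv), Et2O, 0 °C
Reagents that add atoms: phosphorus tribromide, BrP(Br)Br
Why: Bromination of a primary allylic alcohol with PBr3; the primary bromide with the trisubstituted alkene is the preferred allylic isomer and the (E) geometry is retained. The volatile bromide is used as a dried solution.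

Step 4
Reactants: 4 dimethyl 2-[6-(dimethoxymethyl)-2,3,4-trimethoxyphenyl]malonate; 6 (E)-1-bromo-2-methylbut-2-ene
Product: 7 dimethyl 2-[6-(dimethoxymethyl)-2,3,4-trimethoxyphenyl]-2-[(E)-2-methylbut-2-en-1-yl]malonate
Conditions: NaH, DMF, 0 °C; then 6, 0 °C → rt
Reagents that add atoms: none
Why: Malonic ester alkylation: SN2 attack of the sodium enolate on the primary allylic bromide builds the quaternary carbon Cs and keeps the (E)-alkene. The two ester arms remain identical, so Cs is not a stereocentre.

Step 5
Reactants: 7 dimethyl 2-[6-(dimethoxymethyl)-2,3,4-trimethoxyphenyl]-2-[(E)-2-methylbut-2-en-1-yl]malonate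
Product: 8 dimethyl 2-(6-formyl-2,3,4-trimethoxyphenyl)-2-[(E)-2-methylbut-2-en-1-yl]malonate
Conditions: 1 M aq. HCl, THF, 0 °C → rt
Reagents that add atoms: water, O
Why: Hydrolysis of an electron-rich aryl dimethyl acetal. Dilute acid at low temperature is chosen so that the freed aldehyde does not cyclise without stereocontrol before it meets the chiral catalyst.

Step 6
Reactants: 8 dimethyl 2-(6-formyl-2,3,4-trimethoxyphenyl)-2-[(E)-2-methylbut-2-en-1-yl]malonate
Product: 9 (6S,7S)-cis-alcohol with ring B closed: Cs(CO2Me)2, C9H2, C8(=CH2), C7H(CH3), C6H(OH), hydroxyl cis to the C7 methyl
Conditions: chiral imidodiphosphorimidate HN[P(=NSO2CF3)(O2Ar)]2 (O2Ar = 3,3'-diphenyl-1,1'-binaphthalene-2,2'-diolate, single enantiomer, 5 mol%), CH2Cl2 (0.02 M), 5 Å molecular sieves, −40 to −20 °C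
Reagents that add atoms: none
Why: Proposed new method: the confined chiral Brønsted acid activates the aldehyde by hydrogen bonding or protonation inside its pocket, the alkene carbon C7 attacks the carbonyl carbon C6 and a hydrogen of the C8 methyl passes to the carbonyl oxygen through a six-membered array, in a concerted but asynchronous process with positive charge building on tertiary C8 and the basic sites of the anion assisting the hydrogen transfer. The closest known reactions are chiral Brønsted acid catalysed carbonyl-ene cyclisations of alkenyl aldehydes to five- and six-membered rings and Lewis acid promoted type 2 carbonyl-ene closures of six- and seven-membered rings; an enantioselective type 2 closure of a benzo-fused seven-membered ring from an aromatic aldehyde has not been shown. Ring B closes as a seven-membered ring in the type 2 mode, exo with respect to the C=O bond and with both alkene carbons inside the new ring, so that C8 is left with an exocyclic methylene. The relative configuration of C6 and C7 follows from the bicyclic transition state, in which the oxygen must lie over the C8 methyl and Ca over C9; with the (E)-alkene this puts the C7 methyl and the new hydroxyl on the same face. The absolute configuration (6S,7S) comes from the catalyst alone, which selects one enantiotopic face of the alkene, because 8 has no stereocentre. The step needs bonding at C7 and not at C8 (which would give a six-membered ring with a quaternary carbon), secured by the charge build-up on tertiary C8, and hydrogen loss from the methyl and not from C9H2, secured by the transition-state geometry in which the oxygen lies over the methyl and away from C9. The geminal esters and the ortho substituents favour the folded conformer, and if the new hydroxyl closes a lactone with one ester nothing is lost, because step 7 reduces lactone and ester to the same triol.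

Step 7
Reactants: 9 (6S,7S)-cis-alcohol diester
Product: 10 (6S,7S)-triol: Cs(CH2OH)2, C8(=CH2), C7H(CH3), C6H(OH)
Conditions: LiAlH4, THF, 0 °C → rt
Reagents that add atoms: none
Why: Exhaustive hydride reduction of both methyl esters to the neopentyl 1,3-diol; the isolated alkene and the stereocentres are untouched. Low temperature limits retro-aldol loss of formaldehyde from the intermediate β-alkoxy ester.

Step 8
Reactants: 10 (6S,7S)-triol
Product: 11 (6S,7S)-acetonide alcohol: the two CH2OH groups on Cs tied as an isopropylidene acetal (spiro-1,3-dioxane), C6 hydroxyl free, C8(=CH2)
Conditions: Me2C(OMe)2, PPTS (cat.), CH2Cl2, rt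
Reagents that add atoms: 2,2-dimethoxypropane, COC(C)(C)OC
Why: Acetonide formation is selective for the 2,2-disubstituted propane-1,3-diol, which closes a six-membered dioxane, and leaves the C6 hydroxyl as the only free hydroxyl for steps 9 and 10. The symmetric acetal keeps Cs non-stereogenic, and PPTS is too weak an acid to ionise the benzylic alcohol.

Step 9
Reactants: 11 (6S,7S)-acetonide alcohol with C8 methylidene
Product: 12 (6S,7S,8R)-acetonide alcohol: C8 methyl trans to the C7 methyl, C6 hydroxyl cis to the C7 methyl
Conditions: H2 (1 atm), [Ir(cod)(PCy3)(py)]PF6 (5 mol%), CH2Cl2, 0 °C → rt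
Reagents that add atoms: none
Why: Hydroxyl-directed homogeneous hydrogenation of a homoallylic alcohol: the cationic iridium centre binds the C6 hydroxyl and the C8 methylidene on the same face and delivers both hydrogens there, so the new C8–H is cis to the C6 oxygen and the C8 methyl ends up trans to the C7 methyl (8R). In the reactive conformer the hydroxyl is pseudoaxial and syn to the alkene, while the cis C7 methyl is pseudoequatorial and out of the way.

Step 10
Reactants: 12 (6S,7S,8R)-acetonide alcohol
Product: 13 (6R,7S,8R)-acetonide benzoate: benzoate trans to the C7 methyl
Conditions: PPh3, DIAD, PhCO2H, toluene, 0 °C → rt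
Reagents that add atoms: benzoic acid, O=C(O)c1ccccc1
Why: Mitsunobu esterification: benzoate displaces the alkoxyphosphonium ion by SN2 from the face opposite to the leaving oxygen, which is also the face remote from the C7 methyl, and inverts C6 from S to R. Ring C is not yet present, so there is no enone that could add the phosphine.

Step 11
Reactants: 13 (6R,7S,8R)-acetonide benzoate
Product: 14 (6R,7S,8R)-diol benzoate: Cs(CH2OH)2
Conditions: AcOH–H2O–THF (3:1:1), 40 °C
Reagents that add atoms: none
Why: Acid-catalysed hydrolysis of the isopropylidene acetal under conditions mild enough to spare the benzylic benzoate; acyl migration to the primary hydroxyls is unlikely because it would need an eight-membered orthoester.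

Step 12
Reactants: 14 (6R,7S,8R)-diol benzoate
Product: 15 (6R,7S,8R)-dialdehyde benzoate: Cs(CHO)2
Conditions: (COCl)2, DMSO, CH2Cl2, −78 °C; Et3N, −78 → 0 °C
Reagents that add atoms: none
Why: Swern oxidation of both neopentyl primary alcohols to the non-enolisable 2,2-disubstituted malonaldehyde; without an α-hydrogen neither epimerisation nor elimination can occur. The dialdehyde is used at once, because quaternary 1,3-dialdehydes lose a formyl group to nucleophiles.

Step 13
Reactants: 15 (6R,7S,8R)-dialdehyde benzoate; 16 1,3-dimethoxyacetone
Product: 20 CNP0201356.1 (6R,7S,8R), via acyclic aldol adduct 17 (not isolated), via cyclic bis-aldol 18 (not isolated), via bis-mesylate 19 (not isolated)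
Conditions: 16, LiN(SiMe3)2 (1.0 equiv), THF, −78 °C, added to 15; LiN(SiMe3)2 (1.1 equiv), −78 → −30 °C; MsCl, −30 → 0 °C; DBU, 0 °C → rt
Reagents that add atoms: none
Why: Double aldol cyclocondensation of a 1,3-dialdehyde with a ketone that has two α-CH2 groups, the reaction type that turns malonaldehydes into phenols and phthalaldehyde into benzotropones, run here in stages: the lithium enolate of 16 adds to one formyl group, a second equivalent of base forms the α'-enolate, which closes the six-membered ring on the second formyl group, and mesylation followed by E1cB elimination gives both enol ether double bonds inside the ring. Closing the ring before dehydration avoids an acyclic enone of the wrong geometry, the non-nucleophilic amide base avoids alkoxide-induced loss of a formyl group, and the four transient stereocentres vanish in the symmetric dienone.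

## Compound list

1 | 2-bromo-3,4,5-trimethoxybenzaldehyde | COc1cc(C=O)c(Br)c(OC)c1OC | starting material
2 | 2-bromo-1-(dimethoxymethyl)-3,4,5-trimethoxybenzene | COC(OC)c1cc(OC)c(OC)c(OC)c1Br | intermediate
3 | dimethyl malonate | COC(=O)CC(=O)OC | starting material
4 | dimethyl 2-[6-(dimethoxymethyl)-2,3,4-trimethoxyphenyl]malonate | COC(OC)c1cc(OC)c(OC)c(OC)c1C(C(=O)OC)C(=O)OC | intermediate
5 | (E)-2-methylbut-2-en-1-ol | C/C=C(\C)CO | starting material
6 | (E)-1-bromo-2-methylbut-2-ene | C/C=C(\C)CBr | intermediate
7 | dimethyl 2-[6-(dimethoxymethyl)-2,3,4-trimethoxyphenyl]-2-[(E)-2-methylbut-2-en-1-yl]malonate | COC(OC)c1cc(OC)c(OC)c(OC)c1C(C/C(C)=C/C)(C(=O)OC)C(=O)OC | intermediate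
8 | dimethyl 2-(6-formyl-2,3,4-trimethoxyphenyl)-2-[(E)-2-methylbut-2-en-1-yl]malonate | O=Cc1cc(OC)c(OC)c(OC)c1C(C/C(C)=C/C)(C(=O)OC)C(=O)OC | intermediate
9 | (6S,7S)-cis-alcohol diester, ring B closed, C8 methylidene | COC(=O)C1(C(=O)OC)CC(=C)[C@H](C)[C@H](O)c2cc(OC)c(OC)c(OC)c21 | intermediate
10 | (6S,7S)-triol, Cs(CH2OH)2, C8 methylidene | OCC1(CO)CC(=C)[C@H](C)[C@H](O)c2cc(OC)c(OC)c(OC)c21 | intermediate
11 | (6S,7S)-acetonide alcohol, C8 methylidene | CC1(C)OCC2(CO1)CC(=C)[C@H](C)[C@H](O)c3cc(OC)c(OC)c(OC)c32 | intermediate
12 | (6S,7S,8R)-acetonide alcohol | CC1(C)OCC2(CO1)C[C@@H](C)[C@H](C)[C@H](O)c3cc(OC)c(OC)c(OC)c32 | intermediate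
13 | (6R,7S,8R)-acetonide benzoate | CC1(C)OCC2(CO1)C[C@@H](C)[C@H](C)[C@@H](OC(=O)c3ccccc3)c4cc(OC)c(OC)c(OC)c42 | intermediate
14 | (6R,7S,8R)-diol benzoate, Cs(CH2OH)2 | OCC1(CO)C[C@@H](C)[C@H](C)[C@@H](OC(=O)c2ccccc2)c2cc(OC)c(OC)c(OC)c21 | intermediate
15 | (6R,7S,8R)-dialdehyde benzoate, Cs(CHO)2 | O=CC1(C=O)C[C@@H](C)[C@H](C)[C@@H](OC(=O)c2ccccc2)c2cc(OC)c(OC)c(OC)c21 | intermediate
16 | 1,3-dimethoxyacetone | COCC(=O)COC | starting material
17 | acyclic aldol adduct of 15 and 16 (mixture at the three new centres) | COCC(=O)C(OC)C(O)C1(C=O)C[C@@H](C)[C@H](C)[C@@H](OC(=O)c2ccccc2)c2cc(OC)c(OC)c(OC)c21 | intermediate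
18 | cyclic bis-aldol, spiro 3,5-dihydroxy-2,6-dimethoxycyclohexanone (mixture at the four new centres) | COC1C(O)C2(C(O)C(OC)C1=O)C[C@@H](C)[C@H](C)[C@@H](OC(=O)c3ccccc3)c3cc(OC)c(OC)c(OC)c32 | intermediate
19 | bis-mesylate of 18 | COC1C(OS(C)(=O)=O)C2(C(OS(C)(=O)=O)C(OC)C1=O)C[C@@H](C)[C@H](C)[C@@H](OC(=O)c3ccccc3)c3cc(OC)c(OC)c(OC)c32 | intermediate
20 | CNP0201356.1, (6R,7S,8R)-spiro-dienone benzoate | COC1=CC2(C=C(OC)C1=O)C[C@@H](C)[C@H](C)[C@@H](OC(=O)c1ccccc1)c1cc(OC)c(OC)c(OC)c12 | target

## Step count and least certain steps

Total: 13 steps. Longest linear sequence: 12 steps (steps 1, 2 and 4 to 13 from 1); step 3 prepares the side-chain bromide.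

**Step 6 (key step).**
- What may go wrong: insufficient enantiofacial discrimination for this hindered, electron-rich aryl aldehyde. The reaction may also be diverted to a stepwise cationic course, with positive charge on C8 followed by loss of a different proton, capture by an ester carbonyl or scrambling of the alkene geometry. The strong acid may ionise the benzylic C6–O bond of the product.
- Why: the aldehyde is deactivated by the para methoxy group and needs a strong acid, and the product is a benzylic alcohol on the same ring.
- Fallback (known chemistry), setting out from 8 and coming back at 10: 8 is cyclised with Me2AlCl (CH2Cl2, −78 to 0 °C), a Lewis acid promoted type 2 carbonyl-ene closure in which the same transition-state geometry should give the racemic cis-alcohol F1. Esterification with (S)-2-methoxy-2-phenylacetic acid (DCC, cat. DMAP, 0 °C) would give the (S)-O-methylmandelate of the (6S,7S)-alcohol F2 and the (S)-O-methylmandelate of the (6R,7R)-alcohol F3, which are separated by chromatography. F2 is then treated with LiAlH4 as in step 7, which removes the auxiliary ester together with the two methyl esters and gives triol 10.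

**Step 13.**
- What may go wrong: loss of a formyl group from the quaternary dialdehyde by retro-Claisen-type cleavage, or addition of a second enolate to the remaining formyl group before the ring closes.
- Why: both formyl groups are equally reactive and the ring closure needs a second, regioselective enolisation.
- Fallback, setting out from 15 and coming back at 20: ring C is closed by an olefination instead of a second aldol. Diethyl (1,3-dimethoxy-2-oxopropyl)phosphonate F4 would be made from lithiated diethyl (methoxymethyl)phosphonate and methyl methoxyacetate and converted into its dianion (NaH, then n-BuLi, THF, −78 °C). The terminal carbon of the dianion should add to one formyl group of 15 to give the acyclic aldol phosphonate F5 (not isolated). On warming, the remaining phosphonate carbanion would close the ring on the second formyl group by intramolecular Horner–Wadsworth–Emmons olefination to the spiro hydroxy enone F6. Mesylation to the mesylate F7 and elimination with DBU would give 20.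

**Step 10.**
- What may go wrong: elimination towards a C6=C7 alkene, or ionisation at the benzylic carbon competing with the SN2 displacement and eroding the inversion.
- Why: the alcohol is secondary, benzylic on an electron-rich ring and flanked by the C7 methyl.
- Fallback, setting out from 12 and coming back at 13: oxidation with DMP (NaHCO3, CH2Cl2) would give the C6 ketone F8. Reduction with NaBH4 (MeOH, 0 °C), by axial attack of the small hydride, should give mainly the equatorial (6R)-alcohol F9; any (6S)-epimer is 12 itself and is recycled. Benzoylation of F9 (BzCl, DMAP, pyridine) gives 13.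

**Step 9.**
- What may go wrong: undirected hydrogenation from the opposite face, or migration of the double bond into the ring before reduction.
- Why: the directing effect depends on the conformer with a pseudoaxial hydroxyl, and cationic iridium hydrides can isomerise 1,1-disubstituted alkenes.
- Fallback, setting out from 11 and coming back at 12: hydrogen-atom-transfer hydrogenation with Mn(dpm)3 (cat.), PhSiH3 and t-BuOOH in i-PrOH. It proceeds through the tertiary C8 radical and relies on the preference for the equatorial C8 methyl trans to the C7 methyl. No new compound is involved.

**Step 2.**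
- What may go wrong: slow oxidative addition and reductive elimination at the doubly ortho-substituted, electron-rich bromide, so that protodebromination takes over.
- Why: the C–Br bond is flanked by a methoxy group and the acetal.
- Fallback, setting out from 2 and coming back at 4: bromine–lithium exchange (n-BuLi, THF, −78 °C), addition of the aryllithium to dimethyl 2-oxomalonate and acetylation of the alkoxide in the same flask (Ac2O) would give dimethyl 2-acetoxy-2-[6-(dimethoxymethyl)-2,3,4-trimethoxyphenyl]malonate F10. SmI2 (THF–MeOH) then removes the doubly ester-activated acetoxy group and gives 4.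

## Further compounds

F1 | step 6 | racemic cis-alcohol diester (both enantiomers of 9) | COC(=O)C1(C(=O)OC)CC(=C)[C@H](C)[C@H](O)c2cc(OC)c(OC)c(OC)c21.COC(=O)C1(C(=O)OC)CC(=C)[C@@H](C)[C@@H](O)c2cc(OC)c(OC)c(OC)c21
F2 | step 6 | (S)-O-methylmandelate of the (6S,7S)-alcohol | COC(=O)C1(C(=O)OC)CC(=C)[C@H](C)[C@H](OC(=O)[C@@H](OC)c2ccccc2)c2cc(OC)c(OC)c(OC)c21
F3 | step 6 | (S)-O-methylmandelate of the (6R,7R)-alcohol | COC(=O)C1(C(=O)OC)CC(=C)[C@@H](C)[C@@H](OC(=O)[C@@H](OC)c2ccccc2)c2cc(OC)c(OC)c(OC)c21
F4 | step 13 | diethyl (1,3-dimethoxy-2-oxopropyl)phosphonate | CCOP(=O)(OCC)C(OC)C(=O)COC
F5 | step 13 | acyclic aldol phosphonate from 15 and F4 (mixture at the new centres) | CCOP(=O)(OCC)C(OC)C(=O)C(OC)C(O)C1(C=O)C[C@@H](C)[C@H](C)[C@@H](OC(=O)c2ccccc2)c2cc(OC)c(OC)c(OC)c21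
F6 | step 13 | spiro 5-hydroxy-2,6-dimethoxycyclohex-2-enone (mixture at the new centres) | COC1=CC2(C(O)C(OC)C1=O)C[C@@H](C)[C@H](C)[C@@H](OC(=O)c3ccccc3)c3cc(OC)c(OC)c(OC)c32
F7 | step 13 | mesylate of F6 | COC1=CC2(C(OS(C)(=O)=O)C(OC)C1=O)C[C@@H](C)[C@H](C)[C@@H](OC(=O)c3ccccc3)c3cc(OC)c(OC)c(OC)c32
F8 | step 10 | (7S,8R)-C6 ketone acetonide | CC1(C)OCC2(CO1)C[C@@H](C)[C@H](C)C(=O)c1cc(OC)c(OC)c(OC)c12
F9 | step 10 | (6R,7S,8R)-acetonide alcohol (C6 epimer of 12) | CC1(C)OCC2(CO1)C[C@@H](C)[C@H](C)[C@@H](O)c1cc(OC)c(OC)c(OC)c12
F0 | step 9 | none | none
F10 | step 2 | dimethyl 2-acetoxy-2-[6-(dimethoxymethyl)-2,3,4-trimethoxyphenyl]malonate | COC(OC)c1cc(OC)c(OC)c(OC)c1C(OC(C)=O)(C(=O)OC)C(=O)OC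
A1 | alternative 1 | α-aryl aldehyde with C7/C8 side chain and silyl-protected C6 alcohol | O=CC(C[C@@H](C)[C@H](C)CO[Si](C)(C)C(C)(C)C)c1ccc(OC)c(OC)c1OC
A2 | alternative 1 | 1-methoxybut-3-en-2-one | COCC(=O)C=C
A3 | alternative 1 | 4-aryl-4-alkyl-2-methoxycyclohex-2-enone (epimers at the quaternary carbon) | COC1=CC(CCC1=O)(C[C@@H](C)[C@H](C)CO[Si](C)(C)C(C)(C)C)c1ccc(OC)c(OC)c1OC
A4 | alternative 2 | benzocycloheptenone with C6 ketone, C7=C8 alkene and geminal diester | COC(=O)C1(C(=O)OC)CC=CC(=O)c2cc(OC)c(OC)c(OC)c21
A5 | alternative 2 | trans-7,8-dimethyl benzosuberone geminal diester | COC(=O)C1(C(=O)OC)C[C@@H](C)[C@H](C)C(=O)c2cc(OC)c(OC)c(OC)c21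
A6 | alternative 3 | spiro-indanone with ketal-protected cyclohexanone | O=C1CC2(CCC3(CC2)OCCO3)c2c(OC)c(OC)c(OC)cc21
A7 | alternative 3 | but-2-yne | CC#CC
A8 | alternative 3 | 7,8-dimethyl benzocycloheptenone with tetrasubstituted C7=C8 alkene | O=C1C(C)=C(C)CC2(CCC3(CC2)OCCO3)c2c(OC)c(OC)c(OC)cc21
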